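Ring A is closed last onto an enantiopure ring B that already carries C8, C9 and the side chain. Suzuki coupling of the ring-B enol triflate (C10) with a (2E,4Z)-dienylboronate forms C1–C10; the cis-triene so formed closes on heating in the same flask by disrotatory 6π electrocyclisation, forming C4–C5 and leaving the C1=C10 alkene in place. The step exploits the allylic relationship in ring A between the C1=C10 double bond and the C4 (quaternary)–C5 (methine) bond: alkene geometry sets C4 against C5, the pseudoaxial C9 methyl sets the face. The precursors are a cyclohexenyl triflate and a linear dienoate boronate. Diimide reduction of C2=C3 and Sharpless epoxidation finish.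

Key step: step 8

Remark: halimane numbering is used throughout (ring A = C1–C5, C10; ring B = C5–C10; C4 carries the ester, C9 the side chain C11–C16); target configuration is 4S,5R,8R,9S,13S,14S.

Step 1
Reactants: 1 2-methylcyclohex-2-en-1-one
Product: 3 trimethyl{[(3R)-2,3-dimethylcyclohex-1-en-1-yl]oxy}silane, via aluminium enolate 2 (not isolated)
Conditions: AlMe3, Cu(O2CC4H3S) (copper thiophene-2-carboxylate, cat.), BINOL-derived bis(1-phenylethyl)amine phosphoramidite (cat., the enantiomer that gives 3R), Et2O, −30 °C; then TMSOTf, −30 → 0 °C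
Reagents that add atoms: trimethylaluminium, C[Al](C)C; trimethylsilyl trifluoromethanesulfonate, C[Si](C)(C)OS(=O)(=O)C(F)(F)F
Why: Copper-catalysed asymmetric conjugate addition of methyl to the enone, in which the chiral phosphoramidite–copper complex selects the enone face and sets C8 as R, followed by O-silylation of the aluminium enolate, which stores the tetrasubstituted enolate regiochemistry for step 2.

Step 2
Reactants: 3 trimethyl{[(3R)-2,3-dimethylcyclohex-1-en-1-yl]oxy}silane; 4 methyl vinyl ketone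
Product: 5 (2S,3R)-2,3-dimethyl-2-(3-oxobutyl)cyclohexan-1-one
Conditions: TiCl4, CH2Cl2, −78 °C; then H2O
Reagents that add atoms: none
Why: Mukaiyama–Michael addition in which the TiCl4-activated enone is attacked by the tetrasubstituted silyl enol ether on the face anti to the adjacent C8 methyl (pseudoaxial to avoid A(1,2) strain), so the new C9–C11 bond is trans to that methyl, the two methyls end cis and C9 is set as S.

Step 3
Reactants: 5 (2S,3R)-2,3-dimethyl-2-(3-oxobutyl)cyclohexan-1-one; 6 triethyl phosphonoacetate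
Product: 7 ethyl (2E)-5-[(1S,2R)-1,2-dimethyl-6-oxocyclohexyl]-3-methylpent-2-enoate
Conditions: NaH, THF, 0 → 50 °C
Reagents that add atoms: none
Why: Horner–Wadsworth–Emmons olefination should occur only at the unhindered methyl ketone (the ring ketone is flanked by quaternary C9) and is expected to favour the E-enoate, the minor Z isomer to be removed by chromatography.

Step 4
Reactants: 7 ethyl (2E)-5-[(1S,2R)-1,2-dimethyl-6-oxocyclohexyl]-3-methylpent-2-enoate
Product: 8 ethyl (2E)-5-[(1S,6R)-1,6-dimethyl-2-(trifluoromethanesulfonyloxy)cyclohex-2-en-1-yl]-3-methylpent-2-enoate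
Conditions: Tf2O, 2,6-di-tert-butyl-4-methylpyridine, CH2Cl2, 0 °C → rt
Reagents that add atoms: trifluoromethanesulfonic anhydride, O=S(=O)(OS(=O)(=O)C(F)(F)F)C(F)(F)F
Why: Enol triflate formation by O-triflation of the ketone and loss of a C5 proton is regiospecific because C9 is quaternary and only C5 carries α-hydrogens, and these non-basic conditions leave the enoate untouched.

Step 5
Reactants: 8 ethyl (2E)-5-[(1S,6R)-1,6-dimethyl-2-(trifluoromethanesulfonyloxy)cyclohex-2-en-1-yl]-3-methylpent-2-enoate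
Product: 9 (5R,6S)-6-[(3E)-5-hydroxy-3-methylpent-3-en-1-yl]-5,6-dimethylcyclohex-1-en-1-yl trifluoromethanesulfonate
Conditions: iBu2AlH (DIBAL-H), CH2Cl2, −78 °C; aq. potassium sodium tartrate
Reagents that add atoms: none
Why: DIBAL-H 1,2-reduction of the conjugated ester to the allylic alcohol at low temperature should leave the alkene geometry and the enol triflate untouched.

Step 6
Reactants: 10 ethyl (2Z)-3-iodoprop-2-enoate; 11 methyl 2-(triphenylphosphoranylidene)propanoate
Product: 13 methyl (2E,4Z)-5-iodo-2-methylpenta-2,4-dienoate, via (2Z)-3-iodoprop-2-enal 12 (not isolated)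
Conditions: iBu2AlH, CH2Cl2, −78 °C; then 11, −78 °C → rt
Reagents that add atoms: none
Why: Partial DIBAL-H reduction stops at the aluminium hemiacetal at −78 °C and the aldehyde released is trapped at once by the stabilised ylide in an E-selective Wittig reaction, so the labile (Z)-iodoalkene is kept cold and should retain its geometry.

Step 7
Reactants: 13 methyl (2E,4Z)-5-iodo-2-methylpenta-2,4-dienoate
Product: 14 methyl (2E,4Z)-2-methyl-5-(4,4,5,5-tetramethyl-1,3,2-dioxaborolan-2-yl)penta-2,4-dienoate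
Conditions: B2pin2, PdCl2(PPh3)2 (cat.), PPh3, KOPh, toluene, 50 °C
Reagents that add atoms: bis(pinacolato)diboron, CC1(C)OB(OC1(C)C)B1OC(C)(C)C(C)(C)O1
Why: Miyaura borylation (oxidative addition of zerovalent palladium to the alkenyl iodide, transmetallation with the diboron promoted by the weak phenoxide base, reductive elimination) should give the alkenylboronate with retention of the Z geometry, the weak base disfavouring Suzuki homocoupling.

Step 8
Reactants: 9 (5R,6S)-6-[(3E)-5-hydroxy-3-methylpent-3-en-1-yl]-5,6-dimethylcyclohex-1-en-1-yl trifluoromethanesulfonate; 14 methyl (2E,4Z)-2-methyl-5-(4,4,5,5-tetramethyl-1,3,2-dioxaborolan-2-yl)penta-2,4-dienoate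
Product: 16 methyl (1S,5S,6R,8aR)-5-[(3E)-5-hydroxy-3-methylpent-3-en-1-yl]-1,5,6-trimethyl-1,5,6,7,8,8a-hexahydronaphthalene-1-carboxylate (ring A as the C1=C10/C2=C3 diene), via triene 15 (not isolated)
Conditions: Pd(PPh3)4 (cat.), CsF, 1,4-dioxane, 70 °C; then BHT (cat.), 140 °C, sealed tube
Reagents that add atoms: none
Why: Zerovalent palladium inserts into the C10–OTf bond, the fluoride-activated (Z)-alkenylboronate transmetallates and reductive elimination forms C1–C10 with retention of both alkene geometries, giving triene 15 (C5=C10, cis C1=C2, C3=C4 with the methyl inside), which on heating undergoes thermal disrotatory 6π electrocyclisation that forms C4–C5 and moves the π bonds to C1=C10 and C2=C3. The closest known reaction type is the Suzuki (or Stille) coupling/6π-electrocyclisation cascade to cyclohexa-1,3-dienes, on a hindered cyclohexenyl triflate of the kind used in retinoid couplings. Ring A closes as a six-membered carbocycle by 6π-disrotatory closure between the termini C4 and C5. The C4/C5 relative configuration follows from alkene geometry, since H5 (cis to C1 on the ring alkene) and the C4 methyl (2E-enoate) are both inside groups and rotate to the same face, so the methyl ends cis to H5 and the ester cis to C6; the absolute sense is set by ring B, whose half-chair places the C9 methyl pseudoaxial (C8 methyl equatorial), so C4 should bond to the face of C5 anti to it. The step needs torquoselectivity for that face and ring closure faster than loss of the triene; the [1,7]-hydrogen shift from the inside methyl is reversible and returns the same triene geometry, and the radical inhibitor suppresses oligomerisation.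

Step 9
Reactants: 16 methyl (1S,5S,6R,8aR)-5-[(3E)-5-hydroxy-3-methylpent-3-en-1-yl]-1,5,6-trimethyl-1,5,6,7,8,8a-hexahydronaphthalene-1-carboxylate
Product: 17 methyl (1S,5S,6R,8aR)-5-[(3E)-5-hydroxy-3-methylpent-3-en-1-yl]-1,5,6-trimethyl-1,2,3,5,6,7,8,8a-octahydronaphthalene-1-carboxylate
Conditions: 2-nitrobenzenesulfonohydrazide, Et3N, CH2Cl2, rt
Reagents that add atoms: none
Why: Diimide reduction (concerted syn transfer of two hydrogens) should take the cis-disubstituted C2=C3 of the conjugated diene, the most reactive alkene, while the trisubstituted C1=C10 next to quaternary C9 and the trisubstituted side-chain alkene should react far more slowly and no double-bond migration can occur.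

Step 10
Reactants: 17 methyl (1S,5S,6R,8aR)-5-[(3E)-5-hydroxy-3-methylpent-3-en-1-yl]-1,5,6-trimethyl-1,2,3,5,6,7,8,8a-octahydronaphthalene-1-carboxylate
Product: 18 methyl (1S,5S,6R,8aR)-5-{2-[(2S,3S)-3-(hydroxymethyl)-2-methyloxiran-2-yl]ethyl}-1,5,6-trimethyl-1,2,3,5,6,7,8,8a-octahydronaphthalene-1-carboxylate (CNP0324371.1)
Conditions: Ti(OiPr)4 (cat.), L-(+)-diethyl tartrate (cat.), t-BuOOH, 4 Å molecular sieves, CH2Cl2, −20 °C
Reagents that add atoms: tert-butyl hydroperoxide, CC(C)(C)OO
Why: Sharpless asymmetric epoxidation of the (E)-allylic alcohol, in which the titanium complex of L-(+)-diethyl tartrate delivers oxygen to the face that gives the (13S,14S)-epoxide (the sense that gives the (2S,3S)-epoxy alcohol from geraniol), while C1=C10 is not an allylic alcohol and is left alone.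

Compound list
1 | 2-methylcyclohex-2-en-1-one | CC1=CCCCC1=O | starting material
2 | dimethylaluminium (3R)-2,3-dimethylcyclohex-1-en-1-olate | C[C@@H]1CCCC(O[Al](C)C)=C1C | intermediate
3 | trimethyl{[(3R)-2,3-dimethylcyclohex-1-en-1-yl]oxy}silane | C[C@@H]1CCCC(O[Si](C)(C)C)=C1C | intermediate
4 | methyl vinyl ketone (but-3-en-2-one) | C=CC(C)=O | starting material
5 | (2S,3R)-2,3-dimethyl-2-(3-oxobutyl)cyclohexan-1-one | O=C1CCC[C@@H](C)[C@]1(C)CCC(C)=O | intermediate
6 | triethyl phosphonoacetate | CCOC(=O)CP(=O)(OCC)OCC | starting material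
7 | ethyl (2E)-5-[(1S,2R)-1,2-dimethyl-6-oxocyclohexyl]-3-methylpent-2-enoate | O=C1CCC[C@@H](C)[C@]1(C)CC/C(C)=C/C(=O)OCC | intermediate
8 | ethyl (2E)-5-[(1S,6R)-1,6-dimethyl-2-(trifluoromethanesulfonyloxy)cyclohex-2-en-1-yl]-3-methylpent-2-enoate | FC(F)(F)S(=O)(=O)OC1=CCC[C@@H](C)[C@]1(C)CC/C(C)=C/C(=O)OCC | intermediate
9 | (5R,6S)-6-[(3E)-5-hydroxy-3-methylpent-3-en-1-yl]-5,6-dimethylcyclohex-1-en-1-yl trifluoromethanesulfonate | FC(F)(F)S(=O)(=O)OC1=CCC[C@@H](C)[C@]1(C)CC/C(C)=C/CO | intermediate
10 | ethyl (2Z)-3-iodoprop-2-enoate | CCOC(=O)/C=C\I | starting material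
11 | methyl 2-(triphenylphosphoranylidene)propanoate | COC(=O)C(C)=P(c1ccccc1)(c1ccccc1)c1ccccc1 | starting material
12 | (2Z)-3-iodoprop-2-enal | O=C/C=C\I | intermediate
13 | methyl (2E,4Z)-5-iodo-2-methylpenta-2,4-dienoate | COC(=O)/C(C)=C/C=C\I | intermediate
14 | methyl (2E,4Z)-2-methyl-5-(4,4,5,5-tetramethyl-1,3,2-dioxaborolan-2-yl)penta-2,4-dienoate | COC(=O)/C(C)=C/C=C\B1OC(C)(C)C(C)(C)O1 | intermediate
15 | methyl (2E,4Z)-5-{(5R,6S)-6-[(3E)-5-hydroxy-3-methylpent-3-en-1-yl]-5,6-dimethylcyclohex-1-en-1-yl}-2-methylpenta-2,4-dienoate | COC(=O)/C(C)=C/C=C\C1=CCC[C@@H](C)[C@]1(C)CC/C(C)=C/CO | intermediate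
16 | methyl (1S,5S,6R,8aR)-5-[(3E)-5-hydroxy-3-methylpent-3-en-1-yl]-1,5,6-trimethyl-1,5,6,7,8,8a-hexahydronaphthalene-1-carboxylate | COC(=O)[C@@]1(C)C=CC=C2[C@H]1CC[C@@H](C)[C@]2(C)CC/C(C)=C/CO | intermediate
17 | methyl (1S,5S,6R,8aR)-5-[(3E)-5-hydroxy-3-methylpent-3-en-1-yl]-1,5,6-trimethyl-1,2,3,5,6,7,8,8a-octahydronaphthalene-1-carboxylate | COC(=O)[C@@]1(C)CCC=C2[C@H]1CC[C@@H](C)[C@]2(C)CC/C(C)=C/CO | intermediate
18 | methyl (1S,5S,6R,8aR)-5-{2-[(2S,3S)-3-(hydroxymethyl)-2-methyloxiran-2-yl]ethyl}-1,5,6-trimethyl-1,2,3,5,6,7,8,8a-octahydronaphthalene-1-carboxylate | COC(=O)[C@@]1(C)CCC=C2[C@H]1CC[C@@H](C)[C@]2(C)CC[C@]1(C)O[C@H]1CO | target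

Total step count: 10 (8 on the main line, 2 for boronate 14).
Longest linear sequence: 8 steps (steps 1–5, 8, 9, 10, from 2-methylcyclohex-2-en-1-one).

Steps most likely to fail

Step 8. The electrocyclisation may close on both faces of C5 (poor torquoselectivity), the triene may be drained by hydrogen shift or oligomerisation before it closes, or coupling at the hindered triflate may stall. The fallback sets out from 9 and comes back at 17; it replaces the cascade by a lactone-enolate Claisen ring contraction in which a carbinol at C1 transfers its chirality to C4 and C5. Silylation of 9 (TBSCl, imidazole) gives the silyl ether (5R,6S)-6-[(3E)-5-(tert-butyldimethylsilyloxy)-3-methylpent-3-en-1-yl]-5,6-dimethylcyclohex-1-en-1-yl triflate F1. Nozaki–Hiyama–Kishi coupling of F1 with methyl 5-oxopentanoate (CrCl2, catalytic NiCl2, DMF) forms C1–C10 and gives the allylic alcohol F2 as a mixture at C1. Dess–Martin oxidation gives the enone F3. CBS reduction with the (S)-methyl oxazaborolidine catalyst and catecholborane should give the (R)-alcohol F4, which closes under acid catalysis to the (6R)-δ-lactone F5. LiN(iPr)2 then MeI gives the α-methyl lactone F6, whose new centre is erased in the next operation. LiN(iPr)2, TBSCl and HMPA give the cyclic silyl ketene acetal, which on heating in toluene rearranges (Ireland–Claisen, boat transition state enforced by the ring) to the acid F7 after hydrolysis of the silyl ester; the (R)-carbinol dictates 4S and 5R, and C1=C10 appears directly without a diene stage. TMSCHN2 gives the methyl ester F8, and Bu4NF returns 17.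

Step 7. The Z geometry may erode in the palladium cycle, or the product may be consumed by Suzuki homocoupling with unreacted iodide. The fallback sets out from 11 and comes back at 14; it makes the Z-alkenylboronate by hydroboration instead of borylation. Wittig reaction of 11 with 3-(trimethylsilyl)prop-2-ynal gives methyl (2E)-2-methyl-5-(trimethylsilyl)pent-2-en-4-ynoate F9. K2CO3 in MeOH gives the terminal enyne methyl (2E)-2-methylpent-2-en-4-ynoate F10. Rhodium-catalysed trans-hydroboration ([Rh(cod)Cl]2, P(iPr)3, pinacolborane, Et3N), which proceeds through a vinylidene and places boron cis to the chain, gives 14.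

Step 3. The olefination of the methyl ketone may give insufficient E/Z selectivity (and step 2 upstream may suffer from enone polymerisation). The fallback sets out from 3 and comes back at 9; it fixes the alkene geometry by syn-carbometallation of an alkyne. MeLi regenerates the lithium enolate from 3 and allyl bromide gives, trans to the C8 methyl, (2S,3R)-2,3-dimethyl-2-(prop-2-en-1-yl)cyclohexan-1-one F11. Tf2O with 2,6-di-tert-butyl-4-methylpyridine gives the enol triflate F12. 9-BBN then NaBO3 gives the primary alcohol F13, and Dess–Martin oxidation the aldehyde F14. Ohira–Bestmann homologation (dimethyl (1-diazo-2-oxopropyl)phosphonate, K2CO3, MeOH) gives the terminal alkyne F15. Negishi carboalumination (AlMe3, catalytic Cp2ZrCl2) and trapping of the alkenylalane with paraformaldehyde gives 9.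

Further compounds
F1 | step 8 | (5R,6S)-6-[(3E)-5-(tert-butyldimethylsilyloxy)-3-methylpent-3-en-1-yl]-5,6-dimethylcyclohex-1-en-1-yl trifluoromethanesulfonate | FC(F)(F)S(=O)(=O)OC1=CCC[C@@H](C)[C@]1(C)CC/C(C)=C/CO[Si](C)(C)C(C)(C)C
F2 | step 8 | methyl 5-hydroxy-5-{(5R,6S)-6-[(3E)-5-(tert-butyldimethylsilyloxy)-3-methylpent-3-en-1-yl]-5,6-dimethylcyclohex-1-en-1-yl}pentanoate (both C5 epimers) | COC(=O)CCCC(O)C1=CCC[C@@H](C)[C@]1(C)CC/C(C)=C/CO[Si](C)(C)C(C)(C)C
F3 | step 8 | methyl 5-oxo-5-{(5R,6S)-6-[(3E)-5-(tert-butyldimethylsilyloxy)-3-methylpent-3-en-1-yl]-5,6-dimethylcyclohex-1-en-1-yl}pentanoate | COC(=O)CCCC(=O)C1=CCC[C@@H](C)[C@]1(C)CC/C(C)=C/CO[Si](C)(C)C(C)(C)C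
F4 | step 8 | methyl (5R)-5-hydroxy-5-{(5R,6S)-6-[(3E)-5-(tert-butyldimethylsilyloxy)-3-methylpent-3-en-1-yl]-5,6-dimethylcyclohex-1-en-1-yl}pentanoate | COC(=O)CCC[C@@H](O)C1=CCC[C@@H](C)[C@]1(C)CC/C(C)=C/CO[Si](C)(C)C(C)(C)C
F5 | step 8 | (6R)-6-{(5R,6S)-6-[(3E)-5-(tert-butyldimethylsilyloxy)-3-methylpent-3-en-1-yl]-5,6-dimethylcyclohex-1-en-1-yl}oxan-2-one | O=C1CCC[C@@H](O1)C1=CCC[C@@H](C)[C@]1(C)CC/C(C)=C/CO[Si](C)(C)C(C)(C)C
F6 | step 8 | (6R)-3-methyl-6-{(5R,6S)-6-[(3E)-5-(tert-butyldimethylsilyloxy)-3-methylpent-3-en-1-yl]-5,6-dimethylcyclohex-1-en-1-yl}oxan-2-one (both C3 epimers) | CC1CC[C@@H](OC1=O)C1=CCC[C@@H](C)[C@]1(C)CC/C(C)=C/CO[Si](C)(C)C(C)(C)C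
F7 | step 8 | (1S,5S,6R,8aR)-5-[(3E)-5-(tert-butyldimethylsilyloxy)-3-methylpent-3-en-1-yl]-1,5,6-trimethyl-1,2,3,5,6,7,8,8a-octahydronaphthalene-1-carboxylic acid | OC(=O)[C@@]1(C)CCC=C2[C@H]1CC[C@@H](C)[C@]2(C)CC/C(C)=C/CO[Si](C)(C)C(C)(C)C
F8 | step 8 | methyl (1S,5S,6R,8aR)-5-[(3E)-5-(tert-butyldimethylsilyloxy)-3-methylpent-3-en-1-yl]-1,5,6-trimethyl-1,2,3,5,6,7,8,8a-octahydronaphthalene-1-carboxylate | COC(=O)[C@@]1(C)CCC=C2[C@H]1CC[C@@H](C)[C@]2(C)CC/C(C)=C/CO[Si](C)(C)C(C)(C)C
F9 | step 7 | methyl (2E)-2-methyl-5-(trimethylsilyl)pent-2-en-4-ynoate | COC(=O)/C(C)=C/C#C[Si](C)(C)C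
F10 | step 7 | methyl (2E)-2-methylpent-2-en-4-ynoate | COC(=O)/C(C)=C/C#C
F11 | step 3 | (2S,3R)-2,3-dimethyl-2-(prop-2-en-1-yl)cyclohexan-1-one | O=C1CCC[C@@H](C)[C@]1(C)CC=C
F12 | step 3 | (5R,6S)-5,6-dimethyl-6-(prop-2-en-1-yl)cyclohex-1-en-1-yl trifluoromethanesulfonate | FC(F)(F)S(=O)(=O)OC1=CCC[C@@H](C)[C@]1(C)CC=C
F13 | step 3 | (5R,6S)-6-(3-hydroxypropyl)-5,6-dimethylcyclohex-1-en-1-yl trifluoromethanesulfonate | FC(F)(F)S(=O)(=O)OC1=CCC[C@@H](C)[C@]1(C)CCCO
F14 | step 3 | (5R,6S)-5,6-dimethyl-6-(3-oxopropyl)cyclohex-1-en-1-yl trifluoromethanesulfonate | FC(F)(F)S(=O)(=O)OC1=CCC[C@@H](C)[C@]1(C)CCC=O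
F15 | step 3 | (5R,6S)-6-(but-3-yn-1-yl)-5,6-dimethylcyclohex-1-en-1-yl trifluoromethanesulfonate | FC(F)(F)S(=O)(=O)OC1=CCC[C@@H](C)[C@]1(C)CCC#C
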